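**Assumption:** the target has no stereocentre and no stereogenic double bond (both alkenes are 3-methylbut-2-enyl groups), so it is achiral and no stereocontrol is needed.

## Retrosynthetic overview

1. Target ⇒ 2'-O-methylation and desilylation of a 7,4'-bis-silylated 5,2'-dihydroxy-6,3'-diprenylisoflavone.
2. Key disconnection: both prenyl groups are traced back to C–O bonds, namely 1,1-dimethylallyl ethers on the two "inner" oxygens O5 and O2'. Their only hydrogen-bearing ortho carbons are C6 and C3', so a [3,3] relay fixes the regiochemistry.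
3. These ethers come from 2'-hydroxygenistein after silylation of the two exposed hydroxyls (7-OH, 4'-OH).
4. 2'-Hydroxygenistein ⇒ demethylation of 5,7-dihydroxy-2',4'-dimethoxyisoflavone ⇒ phloroglucinol + 2,4-dimethoxyphenylacetic acid + one carbon from DMF.
5. Ring order: rings A and B are bought; the pyranone ring C is the only ring made (C-acylation, then O1–C2 closure, step 1).

## Route

Step 1
Reactants: 1 phloroglucinol (benzene-1,3,5-triol); 2 2,4-dimethoxyphenylacetic acid
Product: 5 5,7-dihydroxy-2',4'-dimethoxyisoflavone, via deoxybenzoin 3 (not isolated), via enaminone 4 (not isolated)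
Conditions: BF3·OEt2 (medium), 85 °C; then DMF, MsCl, 20 → 75 °C; aq. NaOAc work-up
Reagents that add atoms: N,N-dimethylformamide (DMF), CN(C)C=O
Why: Friedel–Crafts C-acylation of the symmetric triol gives the BF2-chelated deoxybenzoin, its methylene is aminomethylenated by the DMF/MsCl (Vilsmeier-type) reagent, and O-attack on the enaminone with loss of dimethylamine (addition–elimination) closes the pyranone ring by forming O1–C2 (one-pot deoxybenzoin isoflavone synthesis).

Step 2
Reactants: 5 5,7-dihydroxy-2',4'-dimethoxyisoflavone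
Product: 6 5,7,2',4'-tetrahydroxyisoflavone (2'-hydroxygenistein)
Conditions: BBr3 (6 equiv), CH2Cl2, −78 °C → rt; MeOH/H2O quench
Reagents that add atoms: none
Why: BBr3 aryl methyl ether cleavage (Lewis adduct, then bromide SN2 at methyl) frees both B-ring oxygens while the chromone is inert and no alkene is present yet.

Step 3
Reactants: 6 5,7,2',4'-tetrahydroxyisoflavone
Product: 7 5,2'-dihydroxy-7,4'-bis(triisopropylsilyloxy)isoflavone
Conditions: TIPSCl (2.1 equiv), imidazole (4.5 equiv), DMF, 0 °C → rt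
Reagents that add atoms: chlorotriisopropylsilane (TIPSCl), CC(C)[Si](Cl)(C(C)C)C(C)C
Why: Imidazole-mediated silylation with the bulky TIPS group takes only the two exposed, most acidic hydroxyls (7-OH, 4'-OH), because 5-OH is locked in the hydrogen bond to C4=O and 2'-OH is shielded by the ortho chromone ring.

Step 4
Reactants: 7 5,2'-dihydroxy-7,4'-bis(triisopropylsilyloxy)isoflavone
Product: 9 5,2'-dihydroxy-6,3'-bis(3-methylbut-2-enyl)-7,4'-bis(triisopropylsilyloxy)isoflavone, via bis(1,1-dimethylallyl) ether 8 (not isolated)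
Conditions: tert-butyl 2-methylbut-3-en-2-yl carbonate (3 equiv, commercial), Pd(PPh3)4 (5 mol%), THF, 0 °C; filtration through basic alumina; then Eu(fod)3 (10 mol%), PhMe, 80 °C
Reagents that add atoms: tert-butyl 2-methylbut-3-en-2-yl carbonate, C=CC(C)(C)OC(=O)OC(C)(C)C
Why: Proposed new method: Pd(0)-catalysed decarboxylative O-(1,1-dimethylallyl)ation has not been shown on a carbonyl-chelated peri-hydroxyl (chromone 5-OH) nor used to relay a prenyl group from O5 to C6; the tert-butoxide released on decarboxylation deprotonates both free hydroxyls, each phenoxide attacks the more substituted terminus of the (1,1-dimethylallyl)palladium cation (kinetic, outer-sphere Tsuji–Trost etherification, forming the two key C–O bonds), and after removal of Pd the strained tertiary aryl ethers undergo Eu(III)-accelerated aromatic Claisen [3,3] shifts that can only finish at C6 and C3' because the other ortho carbons (C4a, C1') carry no hydrogen, with rearomatisation restoring the 5-OH···O=C4 chelate; the closest known chemistry is Pd-catalysed tert-prenylation of simple phenols followed by Claisen rearrangement of aryl 1,1-dimethylallyl ethers, and the Eu(fod)3-promoted rearrangement of 5-O-prenylflavonoids.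

Step 5
Reactants: 9 5,2'-dihydroxy-6,3'-bis(3-methylbut-2-enyl)-7,4'-bis(triisopropylsilyloxy)isoflavone
Product: 11 2'-methoxylupalbigenin (5,7,4'-trihydroxy-2'-methoxy-6,3'-bis(3-methylbut-2-enyl)isoflavone), via bis-silyl 2'-methyl ether 10 (not isolated)
Conditions: MeOH (3 equiv), PPh3, DIAD, THF, 0 °C → rt; then AcOH, TBAF, 0 °C
Reagents that add atoms: methanol, CO
Why: Mitsunobu O-methylation is neutral, so the aryl silyl ethers survive and only the non-chelated 2'-OH (not the C4=O-chelated 5-OH) is alkylated; acetic acid then destroys residual betaine before buffered fluoride cleaves both Si–O bonds, so the freed 7- and 4'-phenols cannot be methylated and the prenyl/ortho-phenol units see neither strong acid nor strong base.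

## Compound list

1 | phloroglucinol | Oc1cc(O)cc(O)c1 | starting material
2 | 2,4-dimethoxyphenylacetic acid | COc1ccc(CC(=O)O)c(OC)c1 | starting material
3 | 2-(2,4-dimethoxyphenyl)-1-(2,4,6-trihydroxyphenyl)ethanone (deoxybenzoin) | COc1ccc(CC(=O)c2c(O)cc(O)cc2O)c(OC)c1 | intermediate (not isolated)
4 | 2-(2,4-dimethoxyphenyl)-3-(dimethylamino)-1-(2,4,6-trihydroxyphenyl)prop-2-en-1-one (enaminone) | COc1ccc(C(=CN(C)C)C(=O)c2c(O)cc(O)cc2O)c(OC)c1 | intermediate (not isolated)
5 | 5,7-dihydroxy-2',4'-dimethoxyisoflavone | COc1ccc(-c2coc3cc(O)cc(O)c3c2=O)c(OC)c1 | intermediate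
6 | 5,7,2',4'-tetrahydroxyisoflavone (2'-hydroxygenistein) | Oc1ccc(-c2coc3cc(O)cc(O)c3c2=O)c(O)c1 | intermediate
7 | 5,2'-dihydroxy-7,4'-bis(triisopropylsilyloxy)isoflavone | CC(C)[Si](Oc1ccc(-c2coc3cc(O[Si](C(C)C)(C(C)C)C(C)C)cc(O)c3c2=O)c(O)c1)(C(C)C)C(C)C | intermediate
8 | 5,2'-bis(2-methylbut-3-en-2-yloxy)-7,4'-bis(triisopropylsilyloxy)isoflavone | C=CC(C)(C)Oc1cc(O[Si](C(C)C)(C(C)C)C(C)C)ccc1-c1coc2cc(O[Si](C(C)C)(C(C)C)C(C)C)cc(OC(C)(C)C=C)c2c1=O | intermediate (not isolated)
9 | 5,2'-dihydroxy-6,3'-bis(3-methylbut-2-enyl)-7,4'-bis(triisopropylsilyloxy)isoflavone | CC(C)=CCc1c(O)c(-c2coc3cc(O[Si](C(C)C)(C(C)C)C(C)C)c(CC=C(C)C)c(O)c3c2=O)ccc1O[Si](C(C)C)(C(C)C)C(C)C | intermediate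
10 | 5-hydroxy-2'-methoxy-6,3'-bis(3-methylbut-2-enyl)-7,4'-bis(triisopropylsilyloxy)isoflavone | COc1c(-c2coc3cc(O[Si](C(C)C)(C(C)C)C(C)C)c(CC=C(C)C)c(O)c3c2=O)ccc(O[Si](C(C)C)(C(C)C)C(C)C)c1CC=C(C)C | intermediate (not isolated)
11 | 2'-methoxylupalbigenin | COc1c(-c2coc3cc(O)c(CC=C(C)C)c(O)c3c2=O)ccc(O)c1CC=C(C)C | target

## Step count and risks

Total step count: 5 (steps 1, 4 and 5 are telescoped one-pot sequences). Longest linear sequence: 5 steps, from 1 or 2 to 11.

The three steps most likely to fail: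

**Step 4 (the proposed new step).** Risks are no O-alkylation at the chelated 5-OH, C- instead of O-allylation of the electron-rich A-ring phenoxide, or Pd-mediated isomerisation to linear prenyl ethers. The fallback uses known chemistry and sets out from 7. Copper-catalysed O-propargylation (3-chloro-3-methylbut-1-yne, CuCl2·2H2O cat., DBU, MeCN, 0 °C) gives 5,2'-bis(2-methylbut-3-yn-2-yloxy)-7,4'-bis(triisopropylsilyloxy)isoflavone F1. Lindlar semihydrogenation (H2, Pd/CaCO3–Pb, quinoline, EtOAc) then gives 8, this time isolated. Thermal aromatic Claisen rearrangement (N,N-diethylaniline, 130 °C) brings it back to the route at 9.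

**Step 3.** The risk is partial silylation of 2'-OH or incomplete discrimination between 4'-OH and 2'-OH. The fallback sets out from 6 and replaces steric control and silyl protection by acidity control and acetal protection.
- MOMCl (2.1 equiv), K2CO3, acetone, 0 °C gives 5,2'-dihydroxy-7,4'-bis(methoxymethoxy)isoflavone F2.
- The conditions of step 4 take F2 through 5,2'-bis(2-methylbut-3-en-2-yloxy)-7,4'-bis(methoxymethoxy)isoflavone F3 (not isolated) to 5,2'-dihydroxy-7,4'-bis(methoxymethoxy)-6,3'-bis(3-methylbut-2-enyl)isoflavone F4.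
- Williamson methylation (MeI, K2CO3, acetone) gives 5-hydroxy-2'-methoxy-7,4'-bis(methoxymethoxy)-6,3'-bis(3-methylbut-2-enyl)isoflavone F5.
- Acetal cleavage (3 M HCl, MeOH, 40 °C) comes back to the route at 11.

**Step 5.** Risks are that the doubly ortho-substituted 2'-OH is too hindered for the Mitsunobu reaction, or that over-methylation occurs during desilylation. The fallback sets out from 9 and exchanges the protecting groups so that a base-mediated methylation can be used.
- TBAF/AcOH, THF, 0 °C gives 5,7,2',4'-tetrahydroxy-6,3'-bis(3-methylbut-2-enyl)isoflavone F6.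
- Pivaloyl chloride (2.1 equiv), pyridine, CH2Cl2, 0 °C acylates only the two exposed hydroxyls and gives 5,2'-dihydroxy-6,3'-bis(3-methylbut-2-enyl)isoflavone-7,4'-diyl bis(2,2-dimethylpropanoate) F7.
- MeI, K2CO3, acetone gives 5-hydroxy-2'-methoxy-6,3'-bis(3-methylbut-2-enyl)isoflavone-7,4'-diyl bis(2,2-dimethylpropanoate) F8.
- Methanolysis (K2CO3, MeOH, rt) comes back to the route at 11.

## Further compounds

F1 | step 4 | 5,2'-bis(2-methylbut-3-yn-2-yloxy)-7,4'-bis(triisopropylsilyloxy)isoflavone | C#CC(C)(C)Oc1cc(O[Si](C(C)C)(C(C)C)C(C)C)ccc1-c1coc2cc(O[Si](C(C)C)(C(C)C)C(C)C)cc(OC(C)(C)C#C)c2c1=O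
F2 | step 3 | 5,2'-dihydroxy-7,4'-bis(methoxymethoxy)isoflavone | COCOc1ccc(-c2coc3cc(OCOC)cc(O)c3c2=O)c(O)c1
F3 | step 3 | 5,2'-bis(2-methylbut-3-en-2-yloxy)-7,4'-bis(methoxymethoxy)isoflavone | C=CC(C)(C)Oc1cc(OCOC)ccc1-c1coc2cc(OCOC)cc(OC(C)(C)C=C)c2c1=O
F4 | step 3 | 5,2'-dihydroxy-7,4'-bis(methoxymethoxy)-6,3'-bis(3-methylbut-2-enyl)isoflavone | COCOc1ccc(-c2coc3cc(OCOC)c(CC=C(C)C)c(O)c3c2=O)c(O)c1CC=C(C)C
F5 | step 3 | 5-hydroxy-2'-methoxy-7,4'-bis(methoxymethoxy)-6,3'-bis(3-methylbut-2-enyl)isoflavone | COCOc1ccc(-c2coc3cc(OCOC)c(CC=C(C)C)c(O)c3c2=O)c(OC)c1CC=C(C)C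
F6 | step 5 | 5,7,2',4'-tetrahydroxy-6,3'-bis(3-methylbut-2-enyl)isoflavone | CC(C)=CCc1c(O)ccc(-c2coc3cc(O)c(CC=C(C)C)c(O)c3c2=O)c1O
F7 | step 5 | 5,2'-dihydroxy-6,3'-bis(3-methylbut-2-enyl)isoflavone-7,4'-diyl bis(2,2-dimethylpropanoate) | CC(C)=CCc1c(OC(=O)C(C)(C)C)ccc(-c2coc3cc(OC(=O)C(C)(C)C)c(CC=C(C)C)c(O)c3c2=O)c1O
F8 | step 5 | 5-hydroxy-2'-methoxy-6,3'-bis(3-methylbut-2-enyl)isoflavone-7,4'-diyl bis(2,2-dimethylpropanoate) | CC(C)=CCc1c(OC(=O)C(C)(C)C)ccc(-c2coc3cc(OC(=O)C(C)(C)C)c(CC=C(C)C)c(O)c3c2=O)c1OC
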